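**Retrosynthetic overview**
1. Key disconnection: the two C–O bonds of the oxirane. They are made by hydroxyl-directed oxygen transfer to the tetrasubstituted C21=C23 olefin of an open (seco) diol; this fixes C21 and C23 and stiffens the chain for closure of ring C.
2. Ring C (cyclooctane) is closed last by ring-closing metathesis (C15=C16), then hydrogenated from the convex face (C16) and the C5 alcohol is oxidised.
3. The seco-diol comes from 1,2-addition of a ring-D dienyllithium (from (S)-β-citronellene by zirconocene enyne cyclisation) to ring-AB ketone 16 (sets C25).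
4. Ketone 16: ring B from p-cresol (dearomatisation), a new Cu-catalysed desymmetrising alkenylation (C8, C28), ring A by metathesis, C5–O and C4 by hydroboration, side chain by aldol condensation and Hosomi–Sakurai allylation (C12).

Convention (one line): C1–C28 are the heavy atoms of the target SMILES in the order written (C5 ketone carbon, C8 angular-methyl carbon, C21/C23 epoxide carbons, C25 carbinol carbon); ring A = isopropylcyclopentane, ring B = cyclohexane, ring C = cyclooctane, ring D = methylcyclopentane; a one-pot operation counts as one step.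

**Route**

Step 1
Reactants: 1 4-methylphenol; 2 allyltrimethylsilane
Product: 3 4-allyl-4-methylcyclohexa-2,5-dien-1-one
Conditions: PhI(OAc)2 (1.1 equiv), 2 (3 equiv), (CF3)2CHOH, 0 °C, 15 min
Reagents that add atoms: none
Why: Oxidative dearomatisation (oxidative Hosomi–Sakurai): the phenol is activated as an aryloxy-λ3-iodane and the allylsilane attacks the para carbon; the dienone is achiral.

Step 2
Reactants: 3 4-allyl-4-methylcyclohexa-2,5-dien-1-one; 4 3-methylbut-1-yne
Product: 6 (4R,5S)-4-allyl-4-methyl-5-(3-methylbut-1-en-2-yl)cyclohex-2-en-1-one, via alkenylalane 5 (not isolated)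
Conditions: 4 (1.5 equiv), i-Bu2AlH (1.4 equiv), NiCl2(dppp) (3 mol %), THF, 0 → 22 °C; then 3, Cu(OTf)2 (5 mol %), chiral sulfonate-bearing imidazolinium salt (N-heterocyclic carbene precursor, 5.5 mol %), THF, −50 °C, 12 h; 1 M HCl
Reagents that add atoms: none
Why: Proposed new method: copper-catalysed enantioselective conjugate alkenylation used as a desymmetrisation of a 4,4-dialkylcyclohexa-2,5-dienone; the chiral carbene–alkenylcopper formed by Al-to-Cu transmetalation adds to one of the two enantiotopic enone units, so the ligand fixes C28 (and which enone reacts), while approach anti to the larger allyl group puts the alkenyl group cis to methyl and so defines the quaternary C8; wrong-face addition gives a separable diastereomer, not the enantiomer, and the aluminium enolate prevents a second addition; closest known reactions are carbene–Cu-catalysed conjugate additions of in-situ alkenylalanes to cyclic enones and Cu-catalysed dialkylzinc desymmetrisations of cyclohexadienones.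

Step 3
Reactants: 6 (4R,5S)-4-allyl-4-methyl-5-(3-methylbut-1-en-2-yl)cyclohex-2-en-1-one
Product: 8 (3aR,7aS)-7a-methyl-3-(propan-2-yl)-1,3a,4,6,7,7a-hexahydro-5H-inden-5-one, via bicyclic dienone 7 (not isolated)
Conditions: second-generation Grubbs catalyst (H2IMes)(PCy3)Cl2Ru=CHPh (2 mol %), CH2Cl2, 40 °C; then RhCl(PPh3)3 (5 mol %), H2 (1 atm), 25 °C
Reagents that add atoms: none
Why: Ring-closing metathesis joins the allyl and 1,1-disubstituted alkenyl groups into the trans-fused ring-A cyclopentene, then RhCl(PPh3)3 hydrogenation saturates only the unhindered disubstituted enone C=C; no new stereocentre.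

Step 4
Reactants: 8 (3aR,7aS)-7a-methyl-3-(propan-2-yl)-1,3a,4,6,7,7a-hexahydro-5H-inden-5-one
Product: 9 (3a′R,7a′S)-7a′-methyl-3′-(propan-2-yl)-1′,3a′,4′,6′,7′,7a′-hexahydrospiro[1,3-dioxolane-2,5′-indene]
Conditions: HOCH2CH2OH, pyridinium p-toluenesulfonate (cat.), PhH, reflux (Dean–Stark)
Reagents that add atoms: ethylene glycol, OCCO
Why: Acid-catalysed ketalisation masks the ring-B ketone for the borane step.

Step 5
Reactants: 9 (3a′R,7a′S)-7a′-methyl-3′-(propan-2-yl)-1′,3a′,4′,6′,7′,7a′-hexahydrospiro[1,3-dioxolane-2,5′-indene]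
Product: 12 (2R,3R,3aS,7aS)-2-hydroxy-7a-methyl-3-(propan-2-yl)octahydro-5H-inden-5-one, via alkylborane 10 (not isolated), via hydroxy ketal 11 (not isolated)
Conditions: BH3·THF (2 equiv), THF, 0 °C → rt; NaOH, H2O2, 0 °C; then 2 M HCl, THF, rt
Reagents that add atoms: hydrogen peroxide, OO; borane–tetrahydrofuran, B.C1CCOC1 (boron only in 10)
Why: Hydroboration–oxidation (anti-Markovnikov, syn): borane adds from the face opposite the angular methyl with boron on the less substituted C5, so H-4 and O-5 are both α and the isopropyl group ends cis to the angular methyl (C4 R, C5 R); aqueous acid then removes the ketal.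

Step 6
Reactants: 12 (2R,3R,3aS,7aS)-2-hydroxy-7a-methyl-3-(propan-2-yl)octahydro-5H-inden-5-one; 13 acetaldehyde
Product: 15 (2R,3R,3aS,7aS,6E)-6-ethylidene-2-hydroxy-7a-methyl-3-(propan-2-yl)octahydro-5H-inden-5-one, via aldol adduct 14 (not isolated)
Conditions: LiN(i-Pr)2 (2.2 equiv), THF, −78 °C; 13 (1.5 equiv); H2O; then p-TsOH·H2O (10 mol %), PhMe, 70 °C
Reagents that add atoms: none
Why: Directed aldol addition of the kinetic lithium enolate (deprotonation at C11, the α-carbon remote from the ring fusion, by analogy with trans-fused 3-keto steroids) followed by acid-catalysed dehydration to the conjugated (E)-ethylidene ketone; no stereocentre is kept at C11.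

Step 7
Reactants: 15 (2R,3R,3aS,7aS,6E)-6-ethylidene-2-hydroxy-7a-methyl-3-(propan-2-yl)octahydro-5H-inden-5-one; 2 allyltrimethylsilane
Product: 16 (2R,3R,3aS,6R,7aS)-2-hydroxy-7a-methyl-6-[(2R)-pent-4-en-2-yl]-3-(propan-2-yl)octahydro-5H-inden-5-one
Conditions: 2 (3 equiv), TiCl4 (2.2 equiv), CH2Cl2, −78 °C; then H2O
Reagents that add atoms: none
Why: Hosomi–Sakurai conjugate allylation of the s-cis exocyclic enone: allyl attacks C12 from the α-face, away from the axial angular methyl (C12 R), and the titanium enolate is protonated to the equatorial C11 (R) ketone.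

Step 8
Reactants: 17 (S)-3,7-dimethylocta-1,6-diene ((S)-β-citronellene)
Product: 18 (S)-4-methylhex-5-enal
Conditions: O3 (1.0 equiv), CH2Cl2–pyridine, −78 °C; Me2S
Reagents that add atoms: ozone, [O-][O+]=O
Why: Chemoselective ozonolysis of the electron-rich trisubstituted olefin; the chiral-pool stereocentre (later C17) is untouched.

Step 9
Reactants: 18 (S)-4-methylhex-5-enal
Product: 19 (S)-1,1-dibromo-5-methylhepta-1,6-diene
Conditions: CBr4 (2 equiv), PPh3 (4 equiv), CH2Cl2, 0 °C
Reagents that add atoms: carbon tetrabromide, BrC(Br)(Br)Br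
Why: Corey–Fuchs (Ramirez) dibromo-olefination adds the carbon that becomes C23.

Step 10
Reactants: 19 (S)-1,1-dibromo-5-methylhepta-1,6-diene
Product: 21 (S)-3-methyloct-1-en-6-yne, via lithium acetylide 20 (not isolated)
Conditions: n-BuLi (2.2 equiv), THF, −78 → 0 °C; MeI, −78 °C → rt
Reagents that add atoms: iodomethane, IC
Why: Second stage of the Corey–Fuchs sequence (Br/Li exchange, Fritsch–Buttenberg–Wiechell rearrangement to the acetylide) with C-methylation in the same flask.

Step 11
Reactants: 21 (S)-3-methyloct-1-en-6-yne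
Product: 23 (2R,3S,Z)-1-(1-iodoethylidene)-2-(iodomethyl)-3-methylcyclopentane, via zirconacyclopentene 22 (not isolated)
Conditions: Cp2ZrCl2 (1.1 equiv), n-BuLi (2.2 equiv), THF, −78 °C; 21, −78 °C → rt; I2 (2.5 equiv), 0 °C
Reagents that add atoms: iodine, [I][I]
Why: Negishi zirconocene-mediated enyne bicyclisation forms C16–C21 with Zr on C23 cis to C16 (syn addition across the alkyne), so iodinolysis with retention gives the (Z)-tetrasubstituted alkenyl iodide; the C16 configuration (mainly trans to methyl) does not matter because step 12 erases it.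

Step 12
Reactants: 23 (2R,3S,Z)-1-(1-iodoethylidene)-2-(iodomethyl)-3-methylcyclopentane
Product: 24 (3S,Z)-1-(1-iodoethylidene)-3-methyl-2-methylidenecyclopentane
Conditions: KOt-Bu (1.5 equiv), THF, 0 °C → rt
Reagents that add atoms: none
Why: E2 dehydroiodination of the primary iodide (the only β-hydrogen is on C16) gives the exocyclic methylene; the alkenyl iodide is inert.

Step 13
Reactants: 24 (3S,Z)-1-(1-iodoethylidene)-3-methyl-2-methylidenecyclopentane; 16 (2R,3R,3aS,6R,7aS)-2-hydroxy-7a-methyl-6-[(2R)-pent-4-en-2-yl]-3-(propan-2-yl)octahydro-5H-inden-5-one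
Product: 26 (2R,3R,3aS,5R,6R,7aS)-7a-methyl-5-{(1Z)-1-[(3S)-3-methyl-2-methylidenecyclopentylidene]ethyl}-6-[(2R)-pent-4-en-2-yl]-3-(propan-2-yl)octahydro-1H-indene-2,5-diol, via dienyllithium 25 (not isolated)
Conditions: 24 (1.3 equiv), t-BuLi (2.6 equiv), Et2O, −78 °C; then 16 pre-treated with LiN(SiMe3)2 (1.0 equiv) in THF, −78 → −40 °C; H2O
Reagents that add atoms: none
Why: Iodine–lithium exchange with retention of olefin geometry, then 1,2-addition of the bulky alkenyllithium to the cyclohexanone from the equatorial direction (axial OH cis to the C11 side chain) sets C25 (R); the C5 hydroxyl is carried as its lithium alkoxide.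

Step 14
Reactants: 26 (2R,3R,3aS,5R,6R,7aS)-7a-methyl-5-{(1Z)-1-[(3S)-3-methyl-2-methylidenecyclopentylidene]ethyl}-6-[(2R)-pent-4-en-2-yl]-3-(propan-2-yl)octahydro-1H-indene-2,5-diol
Product: 27 (2R,3R,3aS,5R,6R,7aS)-5-[(2R,3S,5S)-2,5-dimethyl-4-methylidene-1-oxaspiro[2.4]heptan-2-yl]-7a-methyl-6-[(2R)-pent-4-en-2-yl]-3-(propan-2-yl)octahydro-1H-indene-2,5-diol
Conditions: VO(acac)2 (5 mol %), t-BuOOH (1.5 equiv), PhH, 25 °C
Reagents that add atoms: tert-butyl hydroperoxide, CC(C)(C)OO
Why: Hydroxyl-directed epoxidation (Sharpless–Michaelson type): the vanadate ester of the C25 tertiary alcohol delivers oxygen only to the adjacent tetrasubstituted olefin, on the ring-D face opposite the C17 methyl, giving C21 (S) and C23 (R); the other three olefins and the non-allylic C5 alcohol are untouched.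

Step 15
Reactants: 27 (2R,3R,3aS,5R,6R,7aS)-5-[(2R,3S,5S)-2,5-dimethyl-4-methylidene-1-oxaspiro[2.4]heptan-2-yl]-7a-methyl-6-[(2R)-pent-4-en-2-yl]-3-(propan-2-yl)octahydro-1H-indene-2,5-diol
Product: 28 tetracyclic epoxy diol with the (Z)-C15=C16 olefin in ring C, (4R,5R,8S,11R,12R,17S,21S,23R,25R,28S)
Conditions: second-generation Hoveyda–Grubbs catalyst (H2IMes)Cl2Ru=CH(C6H4-2-O-i-Pr) (10 mol %), PhMe (2 mM), 90 °C, argon sparge
Reagents that add atoms: none
Why: Ring-closing metathesis between the terminal olefin and the ring-D exocyclic methylene closes ring C as a trisubstituted cyclooctene; the rigid spiro-epoxide holds the two olefins on the same side, and the ring enforces the Z geometry.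

Step 16
Reactants: 28 tetracyclic epoxy diol with the (Z)-C15=C16 olefin in ring C
Product: 29 C5 alcohol of the target, (4R,5R,8S,11R,12R,16S,17S,21S,23R,25R,28S)
Conditions: H2 (30 bar), Rh/Al2O3 (5 wt % Rh), EtOAc, 25 °C
Reagents that add atoms: none
Why: Heterogeneous hydrogenation delivers hydrogen to C16 from the convex face that carries the epoxide oxygen, opposite the C17 and C23 methyl groups, giving C16 (S) with C15 cis to both the C17 methyl and C23; Rh on Al2O3 is chosen to avoid allylic C–O hydrogenolysis.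

Step 17
Reactants: 29 C5 alcohol of the target
Product: 30 target CNP0332295.1, (4R,8S,11R,12R,16S,17S,21S,23R,25R,28S)
Conditions: Dess–Martin periodinane (1.5 equiv), NaHCO3, CH2Cl2, 0 °C → rt
Reagents that add atoms: none
Why: Dess–Martin oxidation of the only secondary alcohol under buffered, non-enolising conditions, so the kinetically set C4 (isopropyl cis to the angular methyl) is not epimerised; the tertiary alcohol and epoxide are inert.

**Compound list**
1 | 4-methylphenol | Cc1ccc(O)cc1 | starting material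
2 | allyltrimethylsilane | C=CC[Si](C)(C)C | starting material
3 | 4-allyl-4-methylcyclohexa-2,5-dien-1-one | C=CCC1(C)C=CC(=O)C=C1 | intermediate
4 | 3-methylbut-1-yne | CC(C)C#C | starting material
5 | diisobutyl(3-methylbut-1-en-2-yl)alane | CC(C)C(=C)[Al](CC(C)C)CC(C)C | intermediate (not isolated)
6 | (4R,5S)-4-allyl-4-methyl-5-(3-methylbut-1-en-2-yl)cyclohex-2-en-1-one | CC(C)C(=C)[C@@H]1CC(=O)C=C[C@@]1(C)CC=C | intermediate
7 | (3aR,7aR)-7a-methyl-3-(propan-2-yl)-1,3a,4,7a-tetrahydro-5H-inden-5-one | CC(C)C1=CC[C@]2(C)C=CC(=O)C[C@@H]12 | intermediate (not isolated)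
8 | (3aR,7aS)-7a-methyl-3-(propan-2-yl)-1,3a,4,6,7,7a-hexahydro-5H-inden-5-one | CC(C)C1=CC[C@]2(C)CCC(=O)C[C@@H]12 | intermediate
9 | (3a′R,7a′S)-7a′-methyl-3′-(propan-2-yl)-1′,3a′,4′,6′,7′,7a′-hexahydrospiro[1,3-dioxolane-2,5′-indene] | CC(C)C1=CC[C@]2(C)CCC3(OCCO3)C[C@@H]12 | intermediate
10 | C5 alkylborane of 9 (BH2 on C5 and new H on C4, both on the face opposite the angular methyl) | CC(C)[C@H]1[C@H](B)C[C@]2(C)CCC3(OCCO3)C[C@@H]12 | intermediate (not isolated)
11 | (2′R,3′R,3a′S,7a′S)-7a′-methyl-3′-(propan-2-yl)octahydrospiro[1,3-dioxolane-2,5′-inden]-2′-ol | CC(C)[C@H]1[C@H](O)C[C@]2(C)CCC3(OCCO3)C[C@@H]12 | intermediate (not isolated)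
12 | (2R,3R,3aS,7aS)-2-hydroxy-7a-methyl-3-(propan-2-yl)octahydro-5H-inden-5-one | CC(C)[C@H]1[C@H](O)C[C@]2(C)CCC(=O)C[C@@H]12 | intermediate
13 | acetaldehyde | CC=O | starting material
14 | (2R,3R,3aS,6R,7aS)-2-hydroxy-6-(1-hydroxyethyl)-7a-methyl-3-(propan-2-yl)octahydro-5H-inden-5-one (both carbinol epimers) | CC(C)[C@H]1[C@H](O)C[C@]2(C)C[C@H](C(C)O)C(=O)C[C@@H]12 | intermediate (not isolated)
15 | (2R,3R,3aS,7aS,6E)-6-ethylidene-2-hydroxy-7a-methyl-3-(propan-2-yl)octahydro-5H-inden-5-one | CC(C)[C@H]1[C@H](O)C[C@]2(C)C/C(=C\C)C(=O)C[C@@H]12 | intermediate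
16 | (2R,3R,3aS,6R,7aS)-2-hydroxy-7a-methyl-6-[(2R)-pent-4-en-2-yl]-3-(propan-2-yl)octahydro-5H-inden-5-one | CC(C)[C@H]1[C@H](O)C[C@]2(C)C[C@H]([C@H](C)CC=C)C(=O)C[C@@H]12 | intermediate
17 | (S)-3,7-dimethylocta-1,6-diene ((S)-β-citronellene) | C=C[C@@H](C)CCC=C(C)C | starting material
18 | (S)-4-methylhex-5-enal | C=C[C@@H](C)CCC=O | intermediate
19 | (S)-1,1-dibromo-5-methylhepta-1,6-diene | C=C[C@@H](C)CCC=C(Br)Br | intermediate
20 | lithium (S)-5-methylhept-6-en-1-yn-1-ide | C=C[C@@H](C)CCC#C[Li] | intermediate (not isolated)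
21 | (S)-3-methyloct-1-en-6-yne | C=C[C@@H](C)CCC#CC | intermediate
22 | zirconacyclopentene fused to the methylcyclopentane (Cp2Zr bonded to C15 and C23; Cp drawn η1) | CC1=C2CC[C@H](C)[C@H]2C[Zr]1(C1C=CC=C1)C1C=CC=C1 | intermediate (not isolated)
23 | (2R,3S,Z)-1-(1-iodoethylidene)-2-(iodomethyl)-3-methylcyclopentane (major C2 epimer shown) | I/C(C)=C1/CC[C@H](C)[C@H]1CI | intermediate
24 | (3S,Z)-1-(1-iodoethylidene)-3-methyl-2-methylidenecyclopentane | I/C(C)=C1/CC[C@H](C)C1=C | intermediate
25 | (E)-1-[(3S)-3-methyl-2-methylidenecyclopentylidene]ethyllithium | [Li]/C(C)=C1/CC[C@H](C)C1=C | intermediate (not isolated)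
26 | (2R,3R,3aS,5R,6R,7aS)-7a-methyl-5-{(1Z)-1-[(3S)-3-methyl-2-methylidenecyclopentylidene]ethyl}-6-[(2R)-pent-4-en-2-yl]-3-(propan-2-yl)octahydro-1H-indene-2,5-diol | CC(C)[C@H]1[C@H](O)C[C@]2(C)C[C@H]([C@H](C)CC=C)[C@@](O)(/C(C)=C3/CC[C@H](C)C3=C)C[C@@H]12 | intermediate
27 | (2R,3R,3aS,5R,6R,7aS)-5-[(2R,3S,5S)-2,5-dimethyl-4-methylidene-1-oxaspiro[2.4]heptan-2-yl]-7a-methyl-6-[(2R)-pent-4-en-2-yl]-3-(propan-2-yl)octahydro-1H-indene-2,5-diol | CC(C)[C@H]1[C@H](O)C[C@]2(C)C[C@H]([C@H](C)CC=C)[C@@](O)([C@@]3(C)O[C@]34CC[C@H](C)C4=C)C[C@@H]12 | intermediate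
28 | tetracyclic epoxy diol, (Z)-C15=C16 olefin in ring C, (4R,5R,8S,11R,12R,17S,21S,23R,25R,28S) | CC(C)[C@H]1[C@H](O)C[C@]2(C)C[C@@H]3[C@H](C)C/C=C4/[C@@H](C)CC[C@]45O[C@]5(C)[C@@]3(O)C[C@@H]12 | intermediate
29 | C5 alcohol of the target, (4R,5R,8S,11R,12R,16S,17S,21S,23R,25R,28S) | CC(C)[C@H]1[C@H](O)C[C@]2(C)C[C@@H]3[C@H](C)CC[C@H]4[C@@H](C)CC[C@]45O[C@]5(C)[C@@]3(O)C[C@@H]12 | intermediate
30 | target CNP0332295.1, (4R,8S,11R,12R,16S,17S,21S,23R,25R,28S) | CC(C)[C@H]1C(=O)C[C@]2(C)C[C@@H]3[C@H](C)CC[C@H]4[C@@H](C)CC[C@]45O[C@]5(C)[C@@]3(O)C[C@@H]12 | target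

**Totals and risks**
Total step count: 17. Longest linear sequence: 12 (steps 1–7, then 13–17); the ring-D branch (steps 8–12) is 5 steps.

Most likely to fail:

Step 2 (the proposed desymmetrising alkenylation). The enantioselectivity rests on an untested substrate class, and the diastereoselectivity rests only on the methyl/allyl size difference. Fallback, known chemistry, setting out from 3 and coming back at 6: add (3-methylbut-1-en-2-yl)magnesium bromide (from 2-bromo-3-methylbut-1-ene and Mg) to 3 with CuBr·SMe2 (10 mol %) in THF at −40 °C. This substrate-controlled addition anti to allyl gives 6 as a racemate with its enantiomer (4S,5R)-4-allyl-4-methyl-5-(3-methylbut-1-en-2-yl)cyclohex-2-en-1-one F1; preparative chiral HPLC then delivers 6.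

Step 7 (facial selectivity of the Sakurai allylation at C12, controlled only by the angular methyl). Fallback with catalyst control, setting out from 12 and coming back at 16: LiN(i-Pr)2 (2.2 equiv) and Me3SiCl convert 12 into the bis-silyl compound (2R,3R,3aS,7aS)-7a-methyl-3-(propan-2-yl)-2,5-bis(trimethylsilyloxy)-2,3,3a,4,7,7a-hexahydro-1H-indene F2. An organocatalytic Mukaiyama–Michael addition of F2 to (E)-but-2-enal (chiral imidazolidinone salt, iminium catalysis) and acidic work-up give keto aldehyde (3R)-3-[(2R,3R,3aS,6R,7aS)-2-hydroxy-7a-methyl-5-oxo-3-(propan-2-yl)octahydro-1H-inden-6-yl]butanal F3. Ph3P=CH2 (1 equiv, −78 °C) methylenates the aldehyde selectively to give 16.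

Step 15 (ring-closing metathesis to a trisubstituted cyclooctene using a 1,1-disubstituted olefin flanked by a quaternary epoxide carbon). Fallback by reversing the order, setting out from 26 and coming back at 28: ring-close the more flexible dienyl carbinol 26 with the same ruthenium catalyst to the diene diol (C15=C16 and C21=C23 in ring C, otherwise as 28) F4, then carry out the VO(acac)2/t-BuOOH hydroxyl-directed epoxidation on F4 (only the allylic-alcohol olefin reacts, from the face opposite the C17 methyl) to reach 28.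

Further compounds
F1 | step 2 | (4S,5R)-4-allyl-4-methyl-5-(3-methylbut-1-en-2-yl)cyclohex-2-en-1-one | CC(C)C(=C)[C@H]1CC(=O)C=C[C@]1(C)CC=C
F2 | step 7 | (2R,3R,3aS,7aS)-7a-methyl-3-(propan-2-yl)-2,5-bis(trimethylsilyloxy)-2,3,3a,4,7,7a-hexahydro-1H-indene | CC(C)[C@H]1[C@H](O[Si](C)(C)C)C[C@]2(C)CC=C(O[Si](C)(C)C)C[C@@H]12
F3 | step 7 | (3R)-3-[(2R,3R,3aS,6R,7aS)-2-hydroxy-7a-methyl-5-oxo-3-(propan-2-yl)octahydro-1H-inden-6-yl]butanal | CC(C)[C@H]1[C@H](O)C[C@]2(C)C[C@H]([C@H](C)CC=O)C(=O)C[C@@H]12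
F4 | step 15 | diene diol, 28 without the epoxide oxygen (C15=C16 and C21=C23 double bonds) | CC(C)[C@H]1[C@H](O)C[C@]2(C)C[C@@H]3[C@H](C)C/C=C4/[C@@H](C)CC/C4=C(C)/[C@@]3(O)C[C@@H]12
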